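**Strategy.** Everything rests on disconnecting two neighbouring substituents of the benzene ring together: the C1–CH3 bond and the C6–Br bond (ring numbered C1 CH3, C2 Br, C3 OH, C4 OH, C5 Br, C6 Br). C1 is para to the C4 oxygen and its neighbour C6 is para to the C3 oxygen, so the pair maps onto the two identical triple-bond carbons of mirror-symmetric 4,5-dimethoxybenzyne. In one flask the aryne is released from commercial 1,2-dibromo-4,5-dimethoxybenzene (a symmetric ortho-dibromide with both oxygens masked as methyl ethers), adds the methyl of MeMgBr, and the resulting arylmagnesium is brominated. Ether cleavage and bromination of the catechol at C2 and C5 finish the target.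

Key step: step 1

Remark: the target is achiral, so no stereochemical element has to be set. The singly brominated catechols that arise during the twofold bromination are numbered as non-isolated intermediates.

**Step 1**
Reactants: 1 1,2-dibromo-4,5-dimethoxybenzene; 2 methylmagnesium bromide; 3 1,2-dibromotetrachloroethane
Product: 7 1-bromo-4,5-dimethoxy-2-methylbenzene, via 2-bromo-4,5-dimethoxyphenyllithium 4 (not isolated), via 4,5-dimethoxybenzyne 5 (not isolated), via (4,5-dimethoxy-2-methylphenyl)magnesium bromide 6 (not isolated)
Conditions: n-BuLi (1.0 equiv), THF/Et2O, −100 °C, 15 min; MeMgBr (4 equiv), −100 °C to rt (40 °C if needed); BrCl2C–CCl2Br (5 equiv), THF, 0 °C to rt; aq. NH4Cl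
Reagents that add atoms: methylmagnesium bromide 2, C[Mg]Br; 1,2-dibromotetrachloroethane 3, BrC(Cl)(Cl)C(Cl)(Cl)Br
Why: Fast bromine–lithium exchange at one of the two equivalent C–Br bonds of 1 gives the ortho-bromoaryllithium 4, held at −100 °C so that all n-BuLi is consumed before any aryne exists; after the excess of 2 is added and the mixture warms, the ortho-bromoaryl metal (4 or its magnesium counterpart formed by exchange with 2) loses metal bromide and releases aryne 5 gradually into the methyl nucleophile. Carbomagnesiation of the strained triple bond by 2 forms the C1–CH3 bond and leaves magnesium on the neighbouring carbon (6), which attacks a bromine of 3 with expulsion of tetrachloroethene and bromide to form the C6–Br bond. The closest known reaction type is aryne generation from an ortho-dihaloarene with addition of a Grignard reagent and electrophilic quench of the ortho-substituted arylmagnesium, and bromination of arylmagnesium halides with 3 is routine. No ring is closed and no stereocentre is formed. Regioselectivity is not at stake because the mirror plane of 5 makes the two triple-bond carbons identical, so methyl and bromine can only end on adjacent carbons that are each para to a methoxy group. The selectivity actually required is chemoselectivity, secured by exactly one equivalent of n-BuLi (no butyl nucleophile left), by the several-fold excess of 2 over every aryl-metal species (methyl addition should outrun biaryl formation) and by enough 3 to quench all carbon–magnesium bonds.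

**Step 2**
Reactants: 7 1-bromo-4,5-dimethoxy-2-methylbenzene
Product: 9 4-bromo-5-methylbenzene-1,2-diol, via 2,5-dibromo-6-methyl-1,3,2-benzodioxaborole 8 (not isolated)
Conditions: BBr3 (3 equiv), CH2Cl2, −78 °C to rt; then H2O, 0 °C
Reagents that add atoms: none
Why: Lewis acid ether cleavage, in which BBr3 complexes each methoxy oxygen and bromide removes the methyl group by SN2 attack, the catechol staying bound as cyclic bromoborate 8 until water releases it, while the aryl bromide and the ring methyl are inert to BBr3.

**Step 3**
Reactants: 9 4-bromo-5-methylbenzene-1,2-diol
Product: 12 3,4,6-tribromo-5-methylbenzene-1,2-diol, via 3,5-dibromo-4-methylbenzene-1,2-diol 10 (not isolated), via 3,4-dibromo-5-methylbenzene-1,2-diol 11 (not isolated)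
Conditions: Br2 (2.1 equiv), AcOH, rt, dark; aq. Na2S2O4 work-up
Reagents that add atoms: bromine, BrBr
Why: Electrophilic aromatic bromination of an activated catechol, in which the only two unsubstituted ring carbons (C2 and C5) are each ortho to a hydroxyl, so either mono-bromination product 10 or 11 should converge on 12 with the second equivalent of Br2, and the Na2S2O4 wash returns any ortho-quinone formed by oxidation to the catechol.

**Compound list**
1 | 1,2-dibromo-4,5-dimethoxybenzene | COc1cc(Br)c(Br)cc1OC | starting material
2 | methylmagnesium bromide | C[Mg]Br | starting material
3 | 1,2-dibromotetrachloroethane | BrC(Cl)(Cl)C(Cl)(Cl)Br | starting material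
4 | 2-bromo-4,5-dimethoxyphenyllithium | [Li]c1cc(OC)c(OC)cc1Br | intermediate (not isolated)
5 | 4,5-dimethoxybenzyne | COC1=CC#CC=C1OC | intermediate (not isolated)
6 | (4,5-dimethoxy-2-methylphenyl)magnesium bromide | Cc1cc(OC)c(OC)cc1[Mg]Br | intermediate (not isolated)
7 | 1-bromo-4,5-dimethoxy-2-methylbenzene | Cc1cc(OC)c(OC)cc1Br | intermediate
8 | 2,5-dibromo-6-methyl-1,3,2-benzodioxaborole | Cc1cc2OB(Br)Oc2cc1Br | intermediate (not isolated)
9 | 4-bromo-5-methylbenzene-1,2-diol | Cc1cc(O)c(O)cc1Br | intermediate
10 | 3,5-dibromo-4-methylbenzene-1,2-diol | Cc1c(Br)c(O)c(O)cc1Br | intermediate (not isolated)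
11 | 3,4-dibromo-5-methylbenzene-1,2-diol | Cc1cc(O)c(O)c(Br)c1Br | intermediate (not isolated)
12 | 3,4,6-tribromo-5-methylbenzene-1,2-diol | Cc1c(Br)c(O)c(O)c(Br)c1Br | target

**Total step count:** 3
**Longest linear sequence:** 3 steps (1 → 7 → 9 → 12)

**Steps most likely to fail**

Step 1 (key step). The aryne may be captured by the aryl-metal species present in the flask (4, its magnesium counterpart or 6) faster than by the methyl reagent. Alternatively, 4 may lose LiBr before the Grignard reagent is in place. Either way biaryl and oligomeric material would grow at the expense of 7. The fallback uses no aryne. Setting out from 1, aryllithium 4 is formed as in step 1 (n-BuLi, THF/Et2O, −100 °C) and is methylated at that temperature with methyl trifluoromethanesulfonate, an electrophile fast enough to react before elimination. The C1–CH3 bond then comes from SN2 alkylation of the aryllithium, and the C6 bromine is simply the second bromine of 1. This should give 7 directly, where the route is rejoined; no compound outside the list arises (F0).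

Step 3. Bromine may act as an oxidant as well as an electrophile, so that part of the catechol is taken to the ortho-quinone level during substitution and the material is obtained as a catechol/quinone mixture that resists purification. The fallback accepts the oxidation instead of fighting it. Setting out from 9, bromination as in step 3 (through 10 and 11) is followed, without purification, by oxidation of the whole crude product with HNO3 in AcOH, the classical conversion of a perhalogenated catechol into its ortho-quinone. This should give 3,4,6-tribromo-5-methylcyclohexa-3,5-diene-1,2-dione F1, which is isolated by crystallisation. Reduction with Na2S2O4 in EtOAc/water then returns the route to 12.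

Step 2. The electron-rich catechol may be lost through aerial oxidation and through its water solubility during aqueous work-up and isolation. The fallback swaps the order of the last two operations, so that a free catechol appears only in its electron-poor, tribrominated form. Setting out from 7, excess Br2 with catalytic FeBr3 in CH2Cl2 (0 °C to rt, dark) brominates the two remaining ring positions. The reaction passes through 1,3-dibromo-4,5-dimethoxy-2-methylbenzene F2 and 2,3-dibromo-4,5-dimethoxy-1-methylbenzene F3 (neither isolated) to 1,2,4-tribromo-5,6-dimethoxy-3-methylbenzene F4. BBr3 in CH2Cl2 then cleaves both ortho-flanked ethers via the cyclic bromoborate 2,4,5,7-tetrabromo-6-methyl-1,3,2-benzodioxaborole F5 (not isolated), and hydrolysis rejoins the route at 12.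

**Further compounds**
F0 | step 1 | none | none
F1 | step 3 | 3,4,6-tribromo-5-methylcyclohexa-3,5-diene-1,2-dione | CC1=C(Br)C(=O)C(=O)C(Br)=C1Br
F2 | step 2 | 1,3-dibromo-4,5-dimethoxy-2-methylbenzene | Cc1c(Br)c(OC)c(OC)cc1Br
F3 | step 2 | 2,3-dibromo-4,5-dimethoxy-1-methylbenzene | Cc1cc(OC)c(OC)c(Br)c1Br
F4 | step 2 | 1,2,4-tribromo-5,6-dimethoxy-3-methylbenzene | Cc1c(Br)c(OC)c(OC)c(Br)c1Br
F5 | step 2 | 2,4,5,7-tetrabromo-6-methyl-1,3,2-benzodioxaborole | Cc1c(Br)c2OB(Br)Oc2c(Br)c1Br
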